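**Assumption:** the target SMILES has no stereocentre and no stereogenic double bond, so the compound is achiral and needs no enantiocontrol.

## Retrosynthetic overview

1. Target ⇒ tri-O-benzyl alkynyl isoflavone: one neutral hydrogenation (C≡C → CH2CH2, 3 OBn → OH), so the tertiary alcohol/ortho-phenol pair never meets acid and cannot close to a chroman.
2. Alkynyl isoflavone ⇒ 3'-iodo isoflavone + 2-methylbut-3-yn-2-ol (Sonogashira, side chain introduced late).
3. Iodo isoflavone ⇒ β-keto acetal ⇒ 2'-hydroxychalcone: Tl(III) 1,2-aryl shift, then acid closure of the pyranone ring C (the only ring built; rings A and B are bought as arenes).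
4. Chalcone ⇒ 4,6-di-O-benzyl phloroacetophenone + 2-benzyloxy-3-iodo-4,5-dimethoxybenzaldehyde: intermolecular Claisen–Schmidt aldol condensation, the key C–C bond (it ends as C2–C3 of the chromone).
5. Aldehyde ⇐ 3,4-dimethoxyphenol (MOM-directed ortho-lithiation/iodination, Mg-mediated ortho-formylation, benzylation); ketone ⇐ 2,4,6-trihydroxyacetophenone.

## Route

**Step 1**
Reactants: 1 3,4-dimethoxyphenol
Product: 2 1,2-dimethoxy-4-(methoxymethoxy)benzene
Conditions: NaH (1.2 eq), THF/DMF, 0 °C; MOMCl (1.2 eq), 0 °C → rt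
Reagents that add atoms: chloromethyl methyl ether (MOMCl), COCCl
Why: Williamson O-alkylation of the sodium phenoxide with the reactive α-chloro ether installs the MOM group that directs the lithiation in step 2; no stereocentre is formed.

**Step 2**
Reactants: 2 1,2-dimethoxy-4-(methoxymethoxy)benzene
Product: 4 2-iodo-3,4-dimethoxy-1-(methoxymethoxy)benzene, via aryllithium 3 (not isolated)
Conditions: n-BuLi (1.2 eq), THF, 0 °C, 1 h; then I2 (1.3 eq), −78 °C → rt; aq Na2S2O3 work-up
Reagents that add atoms: iodine, II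
Why: Directed ortho-metalation, in which OMOM and the neighbouring OMe cooperate to direct n-BuLi to the carbon between them, followed by iodine quench of the aryllithium, fixes the future side-chain position; no stereocentre.

**Step 3**
Reactants: 4 2-iodo-3,4-dimethoxy-1-(methoxymethoxy)benzene
Product: 5 2-iodo-3,4-dimethoxyphenol
Conditions: conc. HCl (cat.), MeOH, 40 °C
Reagents that add atoms: none
Why: Acid-catalysed acetal exchange (MOM methanolysis) frees the phenol under mild conditions that leave the aryl iodide and the methyl ethers untouched.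

**Step 4**
Reactants: 5 2-iodo-3,4-dimethoxyphenol
Product: 7 2-hydroxy-3-iodo-4,5-dimethoxybenzaldehyde, via benzylic alcohol 6 (not isolated)
Conditions: MgCl2 (2 eq), Et3N (4 eq), (CH2O)n (6 eq), MeCN, reflux; 1 M HCl work-up
Reagents that add atoms: paraformaldehyde (formaldehyde), C=O
Why: Casnati–Skattebøl ortho-formylation, in which the magnesium phenoxide delivers formaldehyde to the only free ortho carbon and a second formaldehyde oxidises the benzylic alkoxide by Oppenauer-type hydride transfer, is well behaved for 2-halophenols.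

**Step 5**
Reactants: 7 2-hydroxy-3-iodo-4,5-dimethoxybenzaldehyde
Product: 8 2-(benzyloxy)-3-iodo-4,5-dimethoxybenzaldehyde
Conditions: BnBr (1.3 eq), K2CO3 (2 eq), DMF, 60 °C
Reagents that add atoms: benzyl bromide, BrCc1ccccc1
Why: Williamson etherification protects the phenol as a benzyl ether that survives base, Tl(III), dilute acid and Pd coupling and leaves at the end by neutral hydrogenolysis.

**Step 6**
Reactants: 9 2,4,6-trihydroxyacetophenone
Product: 10 1-[2,4-bis(benzyloxy)-6-hydroxyphenyl]ethan-1-one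
Conditions: BnBr (2.05 eq), K2CO3 (2.2 eq), DMF, 0 °C → rt
Reagents that add atoms: benzyl bromide, BrCc1ccccc1
Why: Williamson etherification with 2 equiv of BnBr is selective because the ortho-OH hydrogen-bonded to the ketone is the least nucleophilic and stays free.

**Step 7 (key step)**
Reactants: 10 1-[2,4-bis(benzyloxy)-6-hydroxyphenyl]ethan-1-one; 8 2-(benzyloxy)-3-iodo-4,5-dimethoxybenzaldehyde (1.1 eq)
Product: 12 (E)-1-[2,4-bis(benzyloxy)-6-hydroxyphenyl]-3-[2-(benzyloxy)-3-iodo-4,5-dimethoxyphenyl]prop-2-en-1-one, via aldol adduct 11 (not isolated)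
Conditions: KOH (50% aq, 10 eq), EtOH/THF, rt, 36 h; then 1 M HCl to pH 4
Reagents that add atoms: none
Why: Claisen–Schmidt (crossed aldol) condensation, in which the enolate of the methyl ketone adds to the non-enolisable aldehyde and E1cB loss of water gives the thermodynamically favoured E-enone, joins the A- and B-ring fragments; no stereocentre survives.

**Step 8**
Reactants: 12 (E)-chalcone
Product: 13 racemic 1-[2,4-bis(benzyloxy)-6-hydroxyphenyl]-2-[2-(benzyloxy)-3-iodo-4,5-dimethoxyphenyl]-3,3-dimethoxypropan-1-one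
Conditions: Tl(NO3)3·3H2O (1.2 eq), MeOH/CH2Cl2 (3:1), rt, 6 h; filter off TlNO3
Reagents that add atoms: methanol, CO
Why: Thallium(III)-mediated oxidative rearrangement of a chalcone (oxythallation of the enone, 1,2-shift of the electron-rich para-methoxyaryl ring with loss of Tl(I), methanol capture of the oxocarbenium ion) moves ring B to the α-carbon; the new stereocentre is racemic and is destroyed in step 9.

**Step 9**
Reactants: 13 racemic β-keto dimethyl acetal
Product: 15 5,7-bis(benzyloxy)-3-[2-(benzyloxy)-3-iodo-4,5-dimethoxyphenyl]-4H-chromen-4-one, via 2-methoxyisoflavanone 14 (not isolated)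
Conditions: 10% aq HCl, MeOH/THF, 60 °C, 2–3 h
Reagents that add atoms: none
Why: Acid-catalysed transacetalisation by the free 2'-phenol followed by elimination of methanol (cyclodehydration) closes the chromone ring, and nothing acid-labile is present because the tertiary alcohol has not yet been introduced.

**Step 10**
Reactants: 15 iodo-isoflavone; 16 2-methylbut-3-yn-2-ol (3 eq)
Product: 17 5,7-bis(benzyloxy)-3-[2-(benzyloxy)-3-(3-hydroxy-3-methylbut-1-yn-1-yl)-4,5-dimethoxyphenyl]-4H-chromen-4-one
Conditions: PdCl2(PPh3)2 (5 mol%), CuI (10 mol%), Et3N/DMF (1:3), 70 °C, Ar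
Reagents that add atoms: none
Why: Sonogashira coupling of the aryl iodide (the halide best suited to oxidative addition at this di-ortho-substituted position) with the terminal alkyne installs all five side-chain carbons under basic conditions.

**Step 11**
Reactants: 17 alkynyl tri-O-benzyl isoflavone
Product: 19 5,7-dihydroxy-3-[2-hydroxy-3-(3-hydroxy-3-methylbutyl)-4,5-dimethoxyphenyl]-4H-chromen-4-one, via saturated tribenzyl ether 18 (not isolated)
Conditions: H2 (1 atm), 10% Pd/C, EtOAc/MeOH (1:1), rt; stop when debenzylation is complete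
Reagents that add atoms: none
Why: Heterogeneous catalytic hydrogenation saturates the alkyne and then hydrogenolyses the three benzyl ethers under neutral conditions, so the tertiary alcohol cannot cyclise onto the new 2'-phenol, and the chromone C2=C3 bond is reduced much more slowly; no stereocentre is formed.

## Compound list

1 | 3,4-dimethoxyphenol | COc1ccc(O)cc1OC | starting material
2 | 1,2-dimethoxy-4-(methoxymethoxy)benzene | COCOc1ccc(OC)c(OC)c1 | intermediate
3 | [2,3-dimethoxy-6-(methoxymethoxy)phenyl]lithium (formed in the flask) | [Li]c1c(OCOC)ccc(OC)c1OC | intermediate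
4 | 2-iodo-3,4-dimethoxy-1-(methoxymethoxy)benzene | COCOc1ccc(OC)c(OC)c1I | intermediate
5 | 2-iodo-3,4-dimethoxyphenol | COc1ccc(O)c(I)c1OC | intermediate
6 | 6-(hydroxymethyl)-2-iodo-3,4-dimethoxyphenol (formed in the flask as its magnesium salt) | COc1cc(CO)c(O)c(I)c1OC | intermediate
7 | 2-hydroxy-3-iodo-4,5-dimethoxybenzaldehyde | COc1cc(C=O)c(O)c(I)c1OC | intermediate
8 | 2-(benzyloxy)-3-iodo-4,5-dimethoxybenzaldehyde | COc1cc(C=O)c(OCc2ccccc2)c(I)c1OC | intermediate
9 | 2,4,6-trihydroxyacetophenone (phloroacetophenone) | CC(=O)c1c(O)cc(O)cc1O | starting material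
10 | 1-[2,4-bis(benzyloxy)-6-hydroxyphenyl]ethan-1-one | CC(=O)c1c(O)cc(OCc2ccccc2)cc1OCc1ccccc1 | intermediate
11 | racemic 1-[2,4-bis(benzyloxy)-6-hydroxyphenyl]-3-[2-(benzyloxy)-3-iodo-4,5-dimethoxyphenyl]-3-hydroxypropan-1-one (aldol adduct, formed in the flask) | COc1cc(C(O)CC(=O)c2c(O)cc(OCc3ccccc3)cc2OCc2ccccc2)c(OCc2ccccc2)c(I)c1OC | intermediate
12 | (E)-1-[2,4-bis(benzyloxy)-6-hydroxyphenyl]-3-[2-(benzyloxy)-3-iodo-4,5-dimethoxyphenyl]prop-2-en-1-one | COc1cc(/C=C/C(=O)c2c(O)cc(OCc3ccccc3)cc2OCc2ccccc2)c(OCc2ccccc2)c(I)c1OC | intermediate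
13 | racemic 1-[2,4-bis(benzyloxy)-6-hydroxyphenyl]-2-[2-(benzyloxy)-3-iodo-4,5-dimethoxyphenyl]-3,3-dimethoxypropan-1-one | COc1cc(C(C(OC)OC)C(=O)c2c(O)cc(OCc3ccccc3)cc2OCc2ccccc2)c(OCc2ccccc2)c(I)c1OC | intermediate
14 | 5,7-bis(benzyloxy)-3-[2-(benzyloxy)-3-iodo-4,5-dimethoxyphenyl]-2-methoxychroman-4-one (racemic diastereomer mixture, formed in the flask) | COC1Oc2cc(OCc3ccccc3)cc(OCc3ccccc3)c2C(=O)C1c1cc(OC)c(OC)c(I)c1OCc1ccccc1 | intermediate
15 | 5,7-bis(benzyloxy)-3-[2-(benzyloxy)-3-iodo-4,5-dimethoxyphenyl]-4H-chromen-4-one | COc1cc(-c2coc3cc(OCc4ccccc4)cc(OCc4ccccc4)c3c2=O)c(OCc2ccccc2)c(I)c1OC | intermediate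
16 | 2-methylbut-3-yn-2-ol | CC(C)(O)C#C | starting material
17 | 5,7-bis(benzyloxy)-3-[2-(benzyloxy)-3-(3-hydroxy-3-methylbut-1-yn-1-yl)-4,5-dimethoxyphenyl]-4H-chromen-4-one | COc1cc(-c2coc3cc(OCc4ccccc4)cc(OCc4ccccc4)c3c2=O)c(OCc2ccccc2)c(C#CC(C)(C)O)c1OC | intermediate
18 | 5,7-bis(benzyloxy)-3-[2-(benzyloxy)-3-(3-hydroxy-3-methylbutyl)-4,5-dimethoxyphenyl]-4H-chromen-4-one (formed in the flask) | COc1cc(-c2coc3cc(OCc4ccccc4)cc(OCc4ccccc4)c3c2=O)c(OCc2ccccc2)c(CCC(C)(C)O)c1OC | intermediate
19 | 5,7-dihydroxy-3-[2-hydroxy-3-(3-hydroxy-3-methylbutyl)-4,5-dimethoxyphenyl]-4H-chromen-4-one (CNP0192638.0, achiral) | COc1cc(-c2coc3cc(O)cc(O)c3c2=O)c(O)c(CCC(C)(C)O)c1OC | target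

## Summary

Total step count: 11.
Longest linear sequence: 10 steps (1 → 19 through steps 1–5 and 7–11); the A-ring branch is step 6.

**Three steps most likely to fail, with fallbacks**

Step 8 (Tl(III) aryl shift; risk of over-oxidation of the trioxygenated B ring or aurone formation). The fallback sets out from 12 and comes back at 15. Chalcone 12 is first cyclised by intramolecular oxa-Michael addition (NaOAc, EtOH, reflux) to the racemic flavanone 5,7-bis(benzyloxy)-2-[2-(benzyloxy)-3-iodo-4,5-dimethoxyphenyl]chroman-4-one F2. The metal-free 2→3 aryl migration is then done on the closed ring with a hypervalent iodine reagent (PhI(OH)OTs, MeCN, reflux), which gives isoflavone 15 directly and bypasses steps 8 and 9.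

Step 10 (Sonogashira at a di-ortho-substituted, electron-rich aryl iodide; risk of slow coupling and alkyne homocoupling). The fallback sets out from 15 and comes back at 18, hence 19. A copper-free Mizoroki–Heck reaction of 15 with 2-methylbut-3-en-2-ol (Pd(OAc)2, P(o-tol)3, Et3N, DMF, 100 °C) gives (E)-5,7-bis(benzyloxy)-3-[2-(benzyloxy)-3-(3-hydroxy-3-methylbut-1-en-1-yl)-4,5-dimethoxyphenyl]-4H-chromen-4-one F3. Its alkene is saturated under the step 11 conditions to 18, and the same hydrogenolysis then gives 19.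

Step 2 (the whole B-ring pattern depends on lithiation between OMOM and OMe). The fallback sets out from 1 and comes back at 7. Phenol 1 is formylated directly at its less hindered ortho position (MgCl2, Et3N, paraformaldehyde, MeCN, reflux) to 2-hydroxy-4,5-dimethoxybenzaldehyde F1. Electrophilic iodination (NIS, cat. TFA, MeCN, rt) then takes place at the only position activated by both the phenol and a methoxy group (C3) and gives 7. This replaces anionic regiocontrol by electrophilic aromatic substitution and bypasses steps 1–4.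

## Further compounds

F1 | step 2 | 2-hydroxy-4,5-dimethoxybenzaldehyde | COc1cc(C=O)c(O)cc1OC
F2 | step 8 | racemic 5,7-bis(benzyloxy)-2-[2-(benzyloxy)-3-iodo-4,5-dimethoxyphenyl]chroman-4-one | COc1cc(C2CC(=O)c3c(OCc4ccccc4)cc(OCc4ccccc4)cc3O2)c(OCc2ccccc2)c(I)c1OC
F3 | step 10 | (E)-5,7-bis(benzyloxy)-3-[2-(benzyloxy)-3-(3-hydroxy-3-methylbut-1-en-1-yl)-4,5-dimethoxyphenyl]-4H-chromen-4-one | COc1cc(-c2coc3cc(OCc4ccccc4)cc(OCc4ccccc4)c3c2=O)c(OCc2ccccc2)c(/C=C/C(C)(C)O)c1OC
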